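The route rests on cutting the aryl ether bond O1–C8a of the pyran ring (ring C). Because O1 sits on an aromatic carbon of ring A, this bond can be made last by copper-catalysed O-arylation. That closes ring C in one operation without touching the ionisable benzylic C2–O bond or the C2, C3 and C4 stereocentres. All three centres are therefore set in an open chain: an epoxide opening fixes C3/C4 and a Felkin–Anh Grignard addition fixes C2. The precursor is a (1R,2S,3R)-1,3,3-triarylpropan-1-ol with a free hydroxyl at the future C2, a non-migrating triisopropylsilyl ether on the future C3 oxygen, an ortho-iodide on ring A and a chloride on ring D for the late styryl coupling.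

Key step: step 12

Remark: ring A is the benzo ring, ring B the 2-aryl group, ring C the pyran and ring D the 4-aryl group; 3-bromo-4-iodophenol and bis(pinacolboryl)methane are assumed to be purchasable.
Remark: the descriptor of the diaryl carbon reads 3R in the open-chain halides and 4S in the flavans only because ligand priorities change; the geometry is the same throughout.

Step 1
Reactants: 1 5-chlorobenzene-1,3-diol
Product: 2 1,3-bis(benzyloxy)-5-chlorobenzene
Conditions: BnBr, K2CO3, DMF, 60 °C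
Reagents that add atoms: benzyl bromide BrCc1ccccc1
Why: Williamson ether synthesis: both phenoxides are alkylated by benzyl bromide, and the benzyl ethers should survive every later step up to the final Lewis-acid cleavage.

Step 2
Reactants: 2 1,3-bis(benzyloxy)-5-chlorobenzene
Product: 4 2,4-bis(benzyloxy)-6-chlorobenzaldehyde, via iminium chloride 3 (not isolated)
Conditions: POCl3, DMF, 0 → 70 °C; then ice-water
Reagents that add atoms: N,N-dimethylformamide CN(C)C=O; water O
Why: Vilsmeier–Haack formylation: the chloroiminium electrophile should attack the chlorine-flanked carbon that is ortho to one benzyloxy group and para to the other (the carbon between the two ethers is more shielded), as is usual for 1-chloro-3,5-dialkoxybenzenes, and water hydrolyses the iminium salt to the aldehyde.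

Step 3
Reactants: 4 2,4-bis(benzyloxy)-6-chlorobenzaldehyde
Product: 5 ethyl (2E)-3-[2,4-bis(benzyloxy)-6-chlorophenyl]prop-2-enoate
Conditions: (EtO)2P(O)CH2CO2Et, NaH, THF, 0 °C → rt
Reagents that add atoms: triethyl phosphonoacetate CCOC(=O)CP(=O)(OCC)OCC
Why: Horner–Wadsworth–Emmons olefination: the stabilised phosphonate anion gives the E-enoate.

Step 4
Reactants: 5 ethyl (2E)-3-[2,4-bis(benzyloxy)-6-chlorophenyl]prop-2-enoate
Product: 6 (2E)-3-[2,4-bis(benzyloxy)-6-chlorophenyl]prop-2-en-1-ol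
Conditions: iBu2AlH, CH2Cl2, −78 → 0 °C; aq potassium sodium tartrate
Reagents that add atoms: none
Why: 1,2-Hydride reduction of the conjugated ester with iBu2AlH stops at the allylic alcohol and leaves the aryl chloride, the benzyl ethers and the E-alkene alone.

Step 5
Reactants: 6 (2E)-3-[2,4-bis(benzyloxy)-6-chlorophenyl]prop-2-en-1-ol
Product: 7 [(2R,3R)-3-[2,4-bis(benzyloxy)-6-chlorophenyl]oxiran-2-yl]methanol
Conditions: Ti(OiPr)4 (10 mol%), D-(−)-diethyl tartrate (12 mol%), tBuOOH, 4 Å sieves, CH2Cl2, −20 °C; NaOH/brine work-up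
Reagents that add atoms: tert-butyl hydroperoxide CC(C)(C)OO
Why: Sharpless asymmetric epoxidation: D-(−)-tartrate directs oxygen to the face that gives the (2R,3R)-trans-epoxide (the mirror image of what L-(+)-tartrate gives with E-cinnamyl alcohols), which fixes the future C3 and, after inversion in step 7, C4; catalytic loading and a basic work-up spare the acid-sensitive aryl oxirane.

Step 6
Reactants: 8 3-bromo-4-iodophenol
Product: 9 4-(benzyloxy)-2-bromo-1-iodobenzene
Conditions: BnBr, K2CO3, acetone, reflux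
Reagents that add atoms: benzyl bromide BrCc1ccccc1
Why: Williamson ether synthesis of the phenol; both aryl halides are inert to carbonate.

Step 7
Reactants: 7 [(2R,3R)-3-[2,4-bis(benzyloxy)-6-chlorophenyl]oxiran-2-yl]methanol; 9 4-(benzyloxy)-2-bromo-1-iodobenzene
Product: 11 (2S,3R)-3-[4-(benzyloxy)-2-bromophenyl]-3-[2,4-bis(benzyloxy)-6-chlorophenyl]propane-1,2-diol, via aryl Grignard reagent 10 (not isolated)
Conditions: 9, iPrMgCl·LiCl, THF, −40 °C; CuI (20 mol%); then 7 (pre-treated with 1.0 equiv iPrMgCl·LiCl), −40 → −20 °C; aq NH4Cl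
Reagents that add atoms: none
Why: Iodine–magnesium exchange (faster at iodide than bromide; the ortho-bromoaryl Grignard reagent should not form an aryne below about −20 °C) followed by the copper-catalysed SN2 opening of a 3-aryl-2,3-epoxy alcohol by an aryl Grignard reagent: attack at the benzylic C3 anti to the oxirane oxygen inverts that centre and gives the (2S,3R)-diol, with ring A bonded unambiguously through the former iodide carbon.

Step 8
Reactants: 11 (2S,3R)-3-[4-(benzyloxy)-2-bromophenyl]-3-[2,4-bis(benzyloxy)-6-chlorophenyl]propane-1,2-diol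
Product: 13 (2S,3R)-3-[4-(benzyloxy)-2-bromophenyl]-3-[2,4-bis(benzyloxy)-6-chlorophenyl]-1-[(triethylsilyl)oxy]-2-[(triisopropylsilyl)oxy]propane, via primary triethylsilyl ether 12 (not isolated)
Conditions: Et3SiCl, Et3N, DMAP (cat.), CH2Cl2, −20 °C; then iPr3SiOTf, 2,6-lutidine, 0 → 40 °C
Reagents that add atoms: chlorotriethylsilane CC[Si](Cl)(CC)CC; triisopropylsilyl trifluoromethanesulfonate CC(C)[Si](OS(=O)(=O)C(F)(F)F)(C(C)C)C(C)C
Why: Stepwise silylation in one flask: the unhindered primary hydroxyl takes the triethylsilyl group first and the hindered secondary hydroxyl is then forced with the silyl triflate; triisopropylsilyl is chosen for the future C3 oxygen because it neither chelates magnesium (step 11) nor migrates to a neighbouring alkoxide (step 12).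

Step 9
Reactants: 13 (2S,3R)-3-[4-(benzyloxy)-2-bromophenyl]-3-[2,4-bis(benzyloxy)-6-chlorophenyl]-1-[(triethylsilyl)oxy]-2-[(triisopropylsilyl)oxy]propane
Product: 14 (2S,3R)-3-[4-(benzyloxy)-2-iodophenyl]-3-[2,4-bis(benzyloxy)-6-chlorophenyl]-1-[(triethylsilyl)oxy]-2-[(triisopropylsilyl)oxy]propane
Conditions: CuI (10 mol%), NaI, trans-N,N′-dimethylcyclohexane-1,2-diamine (20 mol%), 1,4-dioxane, 110 °C
Reagents that add atoms: sodium iodide [Na+].[I-]
Why: Aromatic Finkelstein reaction: copper/diamine-catalysed halide exchange turns the aryl bromide into the aryl iodide, driven by the insolubility of NaBr in dioxane, while the ring D chloride is inert, so the ring-closing carbon carries the most reactive halide and the spectator carbon the least reactive one.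

Step 10
Reactants: 14 (2S,3R)-3-[4-(benzyloxy)-2-iodophenyl]-3-[2,4-bis(benzyloxy)-6-chlorophenyl]-1-[(triethylsilyl)oxy]-2-[(triisopropylsilyl)oxy]propane
Product: 15 (2S,3R)-3-[4-(benzyloxy)-2-iodophenyl]-3-[2,4-bis(benzyloxy)-6-chlorophenyl]-2-[(triisopropylsilyl)oxy]propanal
Conditions: (COCl)2, DMSO, CH2Cl2, −78 → −30 °C; Et3N, −78 → 0 °C
Reagents that add atoms: none
Why: Swern oxidation applied directly to the primary triethylsilyl ether: the chlorosulfonium reagent exchanges the labile primary silyl group for the alkoxysulfonium ion, which triethylamine fragments to the aldehyde (a known selective oxidation of primary triethylsilyl ethers beside bulky secondary silyl ethers), and the low temperature should keep the α-silyloxy centre from epimerising.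

Step 11
Reactants: 15 (2S,3R)-3-[4-(benzyloxy)-2-iodophenyl]-3-[2,4-bis(benzyloxy)-6-chlorophenyl]-2-[(triisopropylsilyl)oxy]propanal; 16 1-(benzyloxy)-4-bromobenzene
Product: 18 (1R,2S,3R)-1-[4-(benzyloxy)phenyl]-3-[4-(benzyloxy)-2-iodophenyl]-3-[2,4-bis(benzyloxy)-6-chlorophenyl]-2-[(triisopropylsilyl)oxy]propan-1-ol, via aryl Grignard reagent 17 (not isolated)
Conditions: 16, Mg, THF, 40 °C; then 15, THF, −78 °C; aq NH4Cl
Reagents that add atoms: none
Why: Grignard addition to an α-silyloxy aldehyde under Felkin–Anh (Cornforth) control: with the non-chelating silyloxy group anti to the incoming aryl nucleophile the 1,2-anti carbinol (1R) should form, which is the relationship that becomes 2,3-trans in the flavan; at −78 °C the aryl Grignard reagent adds to the aldehyde far faster than it exchanges with the aryl iodide.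

Step 12
Reactants: 18 (1R,2S,3R)-1-[4-(benzyloxy)phenyl]-3-[4-(benzyloxy)-2-iodophenyl]-3-[2,4-bis(benzyloxy)-6-chlorophenyl]-2-[(triisopropylsilyl)oxy]propan-1-ol
Product: 19 (2R,3S,4S)-7-(benzyloxy)-2-[4-(benzyloxy)phenyl]-4-[2,4-bis(benzyloxy)-6-chlorophenyl]-3-[(triisopropylsilyl)oxy]-3,4-dihydro-2H-chromene
Conditions: CuI (20 mol%), 3,4,7,8-tetramethyl-1,10-phenanthroline (40 mol%), Cs2CO3, toluene, 90 °C
Reagents that add atoms: none
Why: Carbonate generates the alkoxide of the C1 hydroxyl (future O1), which binds phenanthroline-ligated monovalent copper; this copper alkoxide activates the carbon–iodine bond on ring A (oxidative addition to a trivalent copper aryl alkoxide) and reductive elimination forms the aryl ether bond O1–C8a. The closest known reaction type is the copper-catalysed intramolecular Ullmann-type O-arylation of secondary alcohols by aryl iodides, which is used to make chromans and flavans. Ring C closes as a six-membered ring in a 6-exo sense at C8a: oxygen attacks the iodine-bearing sp2 carbon, iodide leaves outside the ring, and the C4a–C8a bond of ring A becomes the ring fusion. No stereocentre is formed: because the new bond ends at an sp2 carbon and no bond at C2, C3 or C4 is broken, the (1R,2S,3R) open-chain triad is carried over with retention as the all-trans (2R,3S,4S) flavan. Two chemoselectivities are needed: iodide over the ring D chloride, which sits at a geometrically equivalent ortho position and would also give a six-membered ring, is secured by copper, which should not insert into aryl chlorides at 90 °C; the C1 hydroxyl over the future C3 oxygen is secured by the triisopropylsilyl ether, which should stay in place under carbonate base, so no five-membered dihydrobenzofuran can form.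

Step 13
Reactants: 20 3,4-bis(benzyloxy)benzaldehyde
Product: 21 2-[(E)-2-[3,4-bis(benzyloxy)phenyl]ethenyl]-4,4,5,5-tetramethyl-1,3,2-dioxaborolane
Conditions: bis(pinacolboryl)methane, lithium 2,2,6,6-tetramethylpiperidide, THF, 0 °C; then 20, −78 °C → rt; aq NH4Cl
Reagents that add atoms: bis(4,4,5,5-tetramethyl-1,3,2-dioxaborolan-2-yl)methane CC1(C)OB(CB2OC(C)(C)C(C)(C)O2)OC1(C)C
Why: Boron-Wittig olefination: the lithiated geminal diboronate adds to the aldehyde and the β-alkoxy boronate eliminates a boron–oxygen unit to give the E-alkenyl boronate.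

Step 14
Reactants: 19 (2R,3S,4S)-7-(benzyloxy)-2-[4-(benzyloxy)phenyl]-4-[2,4-bis(benzyloxy)-6-chlorophenyl]-3-[(triisopropylsilyl)oxy]-3,4-dihydro-2H-chromene; 21 2-[(E)-2-[3,4-bis(benzyloxy)phenyl]ethenyl]-4,4,5,5-tetramethyl-1,3,2-dioxaborolane
Product: 22 (2R,3S,4S)-7-(benzyloxy)-2-[4-(benzyloxy)phenyl]-4-[2,4-bis(benzyloxy)-6-[(E)-2-[3,4-bis(benzyloxy)phenyl]ethenyl]phenyl]-3-[(triisopropylsilyl)oxy]-3,4-dihydro-2H-chromene
Conditions: Pd(OAc)2 (5 mol%), 2-dicyclohexylphosphino-2′,6′-dimethoxybiphenyl (SPhos, 10 mol%), K3PO4, toluene/H2O 10:1, 100 °C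
Reagents that add atoms: none
Why: Suzuki–Miyaura coupling: the bulky electron-rich biaryl phosphine lets zerovalent palladium insert into the hindered aryl chloride, and the alkenyl group is transferred with retention of the E geometry; no stereocentre is touched.

Step 15
Reactants: 22 (2R,3S,4S)-7-(benzyloxy)-2-[4-(benzyloxy)phenyl]-4-[2,4-bis(benzyloxy)-6-[(E)-2-[3,4-bis(benzyloxy)phenyl]ethenyl]phenyl]-3-[(triisopropylsilyl)oxy]-3,4-dihydro-2H-chromene
Product: 23 (2R,3S,4S)-7-(benzyloxy)-2-[4-(benzyloxy)phenyl]-4-[2,4-bis(benzyloxy)-6-[(E)-2-[3,4-bis(benzyloxy)phenyl]ethenyl]phenyl]-3,4-dihydro-2H-chromen-3-ol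
Conditions: Bu4NF, THF, 0 → 40 °C; aq NH4Cl
Reagents that add atoms: none
Why: Fluoride-induced desilylation, driven by the strength of the silicon–fluorine bond, removes the triisopropylsilyl ether without affecting benzyl ethers, the alkene or the stereocentres.

Step 16
Reactants: 23 (2R,3S,4S)-7-(benzyloxy)-2-[4-(benzyloxy)phenyl]-4-[2,4-bis(benzyloxy)-6-[(E)-2-[3,4-bis(benzyloxy)phenyl]ethenyl]phenyl]-3,4-dihydro-2H-chromen-3-ol
Product: 24 (2R,3S,4S)-4-[2-[(E)-2-(3,4-dihydroxyphenyl)ethenyl]-4,6-dihydroxyphenyl]-2-(4-hydroxyphenyl)-3,4-dihydro-2H-chromene-3,7-diol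
Conditions: BCl3, pentamethylbenzene, CH2Cl2, −78 °C; MeOH quench
Reagents that add atoms: none
Why: Lewis-acid debenzylation with BCl3 at −78 °C, with pentamethylbenzene as a non-basic benzyl-cation scavenger (Friedel–Crafts trapping), should free all six phenols without hydrogenation, so the E-stilbene alkene survives and the electron-rich rings are not C-benzylated.

Compound list
1 | 5-chlorobenzene-1,3-diol | Oc1cc(O)cc(Cl)c1 | starting material
2 | 1,3-bis(benzyloxy)-5-chlorobenzene | Clc1cc(OCc2ccccc2)cc(OCc2ccccc2)c1 | intermediate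
3 | [2,4-bis(benzyloxy)-6-chlorophenyl]methylidene(dimethyl)iminium chloride | C[N+](C)=Cc1c(OCc2ccccc2)cc(OCc2ccccc2)cc1Cl.[Cl-] | intermediate
4 | 2,4-bis(benzyloxy)-6-chlorobenzaldehyde | O=Cc1c(OCc2ccccc2)cc(OCc2ccccc2)cc1Cl | intermediate
5 | ethyl (2E)-3-[2,4-bis(benzyloxy)-6-chlorophenyl]prop-2-enoate | CCOC(=O)/C=C/c1c(OCc2ccccc2)cc(OCc2ccccc2)cc1Cl | intermediate
6 | (2E)-3-[2,4-bis(benzyloxy)-6-chlorophenyl]prop-2-en-1-ol | OC/C=C/c1c(OCc2ccccc2)cc(OCc2ccccc2)cc1Cl | intermediate
7 | [(2R,3R)-3-[2,4-bis(benzyloxy)-6-chlorophenyl]oxiran-2-yl]methanol | OC[C@H]1O[C@@H]1c1c(OCc2ccccc2)cc(OCc2ccccc2)cc1Cl | intermediate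
8 | 3-bromo-4-iodophenol | Oc1ccc(I)c(Br)c1 | starting material
9 | 4-(benzyloxy)-2-bromo-1-iodobenzene | Brc1cc(OCc2ccccc2)ccc1I | intermediate
10 | [4-(benzyloxy)-2-bromophenyl]magnesium chloride (LiCl complex) | Cl[Mg]c1ccc(OCc2ccccc2)cc1Br | intermediate
11 | (2S,3R)-3-[4-(benzyloxy)-2-bromophenyl]-3-[2,4-bis(benzyloxy)-6-chlorophenyl]propane-1,2-diol | OC[C@@H](O)[C@@H](c1ccc(OCc2ccccc2)cc1Br)c1c(OCc2ccccc2)cc(OCc2ccccc2)cc1Cl | intermediate
12 | (2S,3R)-3-[4-(benzyloxy)-2-bromophenyl]-3-[2,4-bis(benzyloxy)-6-chlorophenyl]-1-[(triethylsilyl)oxy]propan-2-ol | CC[Si](CC)(CC)OC[C@@H](O)[C@@H](c1ccc(OCc2ccccc2)cc1Br)c1c(OCc2ccccc2)cc(OCc2ccccc2)cc1Cl | intermediate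
13 | (2S,3R)-3-[4-(benzyloxy)-2-bromophenyl]-3-[2,4-bis(benzyloxy)-6-chlorophenyl]-1-[(triethylsilyl)oxy]-2-[(triisopropylsilyl)oxy]propane | CC[Si](CC)(CC)OC[C@@H](O[Si](C(C)C)(C(C)C)C(C)C)[C@@H](c1ccc(OCc2ccccc2)cc1Br)c1c(OCc2ccccc2)cc(OCc2ccccc2)cc1Cl | intermediate
14 | (2S,3R)-3-[4-(benzyloxy)-2-iodophenyl]-3-[2,4-bis(benzyloxy)-6-chlorophenyl]-1-[(triethylsilyl)oxy]-2-[(triisopropylsilyl)oxy]propane | CC[Si](CC)(CC)OC[C@@H](O[Si](C(C)C)(C(C)C)C(C)C)[C@@H](c1ccc(OCc2ccccc2)cc1I)c1c(OCc2ccccc2)cc(OCc2ccccc2)cc1Cl | intermediate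
15 | (2S,3R)-3-[4-(benzyloxy)-2-iodophenyl]-3-[2,4-bis(benzyloxy)-6-chlorophenyl]-2-[(triisopropylsilyl)oxy]propanal | O=C[C@@H](O[Si](C(C)C)(C(C)C)C(C)C)[C@@H](c1ccc(OCc2ccccc2)cc1I)c1c(OCc2ccccc2)cc(OCc2ccccc2)cc1Cl | intermediate
16 | 1-(benzyloxy)-4-bromobenzene | Brc1ccc(OCc2ccccc2)cc1 | starting material
17 | [4-(benzyloxy)phenyl]magnesium bromide | Br[Mg]c1ccc(OCc2ccccc2)cc1 | intermediate
18 | (1R,2S,3R)-1-[4-(benzyloxy)phenyl]-3-[4-(benzyloxy)-2-iodophenyl]-3-[2,4-bis(benzyloxy)-6-chlorophenyl]-2-[(triisopropylsilyl)oxy]propan-1-ol | c1ccccc1COc1ccc(cc1)[C@@H](O)[C@@H](O[Si](C(C)C)(C(C)C)C(C)C)[C@@H](c1ccc(OCc2ccccc2)cc1I)c1c(OCc2ccccc2)cc(OCc2ccccc2)cc1Cl | intermediate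
19 | (2R,3S,4S)-7-(benzyloxy)-2-[4-(benzyloxy)phenyl]-4-[2,4-bis(benzyloxy)-6-chlorophenyl]-3-[(triisopropylsilyl)oxy]-3,4-dihydro-2H-chromene | c1ccccc1COc1ccc([C@H]2Oc3cc(OCc4ccccc4)ccc3[C@@H](c3c(OCc4ccccc4)cc(OCc4ccccc4)cc3Cl)[C@@H]2O[Si](C(C)C)(C(C)C)C(C)C)cc1 | intermediate
20 | 3,4-bis(benzyloxy)benzaldehyde | O=Cc1ccc(OCc2ccccc2)c(OCc2ccccc2)c1 | starting material
21 | 2-[(E)-2-[3,4-bis(benzyloxy)phenyl]ethenyl]-4,4,5,5-tetramethyl-1,3,2-dioxaborolane | CC1(C)OB(/C=C/c2ccc(OCc3ccccc3)c(OCc3ccccc3)c2)OC1(C)C | intermediate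
22 | (2R,3S,4S)-7-(benzyloxy)-2-[4-(benzyloxy)phenyl]-4-[2,4-bis(benzyloxy)-6-[(E)-2-[3,4-bis(benzyloxy)phenyl]ethenyl]phenyl]-3-[(triisopropylsilyl)oxy]-3,4-dihydro-2H-chromene | c1ccccc1COc1ccc([C@H]2Oc3cc(OCc4ccccc4)ccc3[C@@H](c3c(OCc4ccccc4)cc(OCc4ccccc4)cc3/C=C/c3ccc(OCc4ccccc4)c(OCc4ccccc4)c3)[C@@H]2O[Si](C(C)C)(C(C)C)C(C)C)cc1 | intermediate
23 | (2R,3S,4S)-7-(benzyloxy)-2-[4-(benzyloxy)phenyl]-4-[2,4-bis(benzyloxy)-6-[(E)-2-[3,4-bis(benzyloxy)phenyl]ethenyl]phenyl]-3,4-dihydro-2H-chromen-3-ol | c1ccccc1COc1ccc([C@H]2Oc3cc(OCc4ccccc4)ccc3[C@@H](c3c(OCc4ccccc4)cc(OCc4ccccc4)cc3/C=C/c3ccc(OCc4ccccc4)c(OCc4ccccc4)c3)[C@@H]2O)cc1 | intermediate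
24 | (2R,3S,4S)-4-[2-[(E)-2-(3,4-dihydroxyphenyl)ethenyl]-4,6-dihydroxyphenyl]-2-(4-hydroxyphenyl)-3,4-dihydro-2H-chromene-3,7-diol | Oc1ccc([C@H]2Oc3cc(O)ccc3[C@@H](c3c(O)cc(O)cc3/C=C/c3ccc(O)c(O)c3)[C@@H]2O)cc1 | target

Total step count: 16. Longest linear sequence: 14 steps (steps 1–5, 7–12 and 14–16; steps 6 and 13 make the side fragments).

Steps most likely to fail

Step 12 (key ring closure). Carbon–oxygen bond formation at the hindered secondary alkoxide may be slow, so that reduction of the carbon–iodine bond, oxidation of the carbinol by β-hydride loss or base-induced silyl transfer take over. The fallback reverses the polarity at C8a and sets out from 18. Miyaura borylation of the aryl iodide (PdCl2(dppf), bis(pinacolato)diboron, KOAc, dioxane, 80 °C; the chloride is left alone) gives (1R,2S,3S)-1-[4-(benzyloxy)phenyl]-3-[4-(benzyloxy)-2-(4,4,5,5-tetramethyl-1,3,2-dioxaborolan-2-yl)phenyl]-3-[2,4-bis(benzyloxy)-6-chlorophenyl]-2-[(triisopropylsilyl)oxy]propan-1-ol F1 (same geometry as 18; the descriptor at C3 changes with the priorities). An intramolecular Chan–Lam etherification (Cu(OAc)2, pyridine, 4 Å sieves, air, CH2Cl2, rt) then joins the free hydroxyl to C8a under oxidative, nearly neutral conditions and comes back to the route at 19.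

Step 7 (arylation of the epoxide). The magnesium salts may ionise the electron-rich aryl oxirane faster than the organocopper species attacks it, leading to rearrangement to carbonyl compounds, chlorohydrin formation or attack at C2; the ortho-bromoaryl magnesium reagent may also be lost through aryne formation. The fallback is a metal-free Friedel–Crafts opening that sets out from 7: commercial 1-(benzyloxy)-3-bromobenzene (excess) and BF3·OEt2 in CH2Cl2 at −78 °C. The arene should attack para to its benzyloxy group at the activated benzylic C3 with inversion; the isomer from attack ortho to the ether would be removed by chromatography. This gives the diol directly and comes back to the route at 11; no new compound is made.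

Step 16 (global debenzylation). Cleaving six benzyl ethers with a Lewis acid may trigger ionisation of the benzylic C2–O1 bond with loss of the C2 configuration, protonation or cyclisation of the electron-rich stilbene, or incomplete cleavage. The fallback moves debenzylation ahead of the alkene and finishes with fluoride only; it sets out from 19. Hydrogenolysis (H2, Pd on carbon, EtOAc, neutral, stopped at full debenzylation so that the aryl chloride is kept) gives (2R,3S,4S)-4-(2-chloro-4,6-dihydroxyphenyl)-2-(4-hydroxyphenyl)-3-[(triisopropylsilyl)oxy]-3,4-dihydro-2H-chromen-7-ol F2. Silylation (tBuMe2SiCl, imidazole, DMF) gives its tetrakis(tert-butyldimethylsilyl) ether F3. Suzuki–Miyaura coupling under the conditions of step 14 joins F3 to 2-[(E)-2-[3,4-bis(tert-butyldimethylsilyloxy)phenyl]ethenyl]-4,4,5,5-tetramethyl-1,3,2-dioxaborolane F4, made from commercial 3,4-bis(tert-butyldimethylsilyloxy)benzaldehyde as in step 13. The product is the fully silylated stilbene flavan (2R,3S,4S)-hexakis-O-(tert-butyldimethylsilyl)-3-O-(triisopropylsilyl) derivative of the target F5. Bu4NF buffered with acetic acid in THF then removes all seven silyl groups and comes back to the route at 24.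

Further compounds
F1 | step 12 | (1R,2S,3S)-1-[4-(benzyloxy)phenyl]-3-[4-(benzyloxy)-2-(4,4,5,5-tetramethyl-1,3,2-dioxaborolan-2-yl)phenyl]-3-[2,4-bis(benzyloxy)-6-chlorophenyl]-2-[(triisopropylsilyl)oxy]propan-1-ol | c1ccccc1COc1ccc(cc1)[C@@H](O)[C@@H](O[Si](C(C)C)(C(C)C)C(C)C)[C@@H](c1ccc(OCc2ccccc2)cc1B1OC(C)(C)C(C)(C)O1)c1c(OCc2ccccc2)cc(OCc2ccccc2)cc1Cl
F0 | step 7 | none | none
F2 | step 16 | (2R,3S,4S)-4-(2-chloro-4,6-dihydroxyphenyl)-2-(4-hydroxyphenyl)-3-[(triisopropylsilyl)oxy]-3,4-dihydro-2H-chromen-7-ol | Oc1ccc([C@H]2Oc3cc(O)ccc3[C@@H](c3c(O)cc(O)cc3Cl)[C@@H]2O[Si](C(C)C)(C(C)C)C(C)C)cc1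
F3 | step 16 | (2R,3S,4S)-7-(tert-butyldimethylsilyloxy)-2-[4-(tert-butyldimethylsilyloxy)phenyl]-4-[2,4-bis(tert-butyldimethylsilyloxy)-6-chlorophenyl]-3-[(triisopropylsilyl)oxy]-3,4-dihydro-2H-chromene | CC(C)(C)[Si](C)(C)Oc1ccc([C@H]2Oc3cc(O[Si](C)(C)C(C)(C)C)ccc3[C@@H](c3c(O[Si](C)(C)C(C)(C)C)cc(O[Si](C)(C)C(C)(C)C)cc3Cl)[C@@H]2O[Si](C(C)C)(C(C)C)C(C)C)cc1
F4 | step 16 | 2-[(E)-2-[3,4-bis(tert-butyldimethylsilyloxy)phenyl]ethenyl]-4,4,5,5-tetramethyl-1,3,2-dioxaborolane | CC1(C)OB(/C=C/c2ccc(O[Si](C)(C)C(C)(C)C)c(O[Si](C)(C)C(C)(C)C)c2)OC1(C)C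
F5 | step 16 | (2R,3S,4S)-7-(tert-butyldimethylsilyloxy)-2-[4-(tert-butyldimethylsilyloxy)phenyl]-4-[2,4-bis(tert-butyldimethylsilyloxy)-6-[(E)-2-[3,4-bis(tert-butyldimethylsilyloxy)phenyl]ethenyl]phenyl]-3-[(triisopropylsilyl)oxy]-3,4-dihydro-2H-chromene | CC(C)(C)[Si](C)(C)Oc1ccc([C@H]2Oc3cc(O[Si](C)(C)C(C)(C)C)ccc3[C@@H](c3c(O[Si](C)(C)C(C)(C)C)cc(O[Si](C)(C)C(C)(C)C)cc3/C=C/c3ccc(O[Si](C)(C)C(C)(C)C)c(O[Si](C)(C)C(C)(C)C)c3)[C@@H]2O[Si](C(C)C)(C(C)C)C(C)C)cc1
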